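(The runs come from a simulation for substances that don't exist, noise included.)

4 questions stand on these 6 flasks, and behind them a decision for the next run: if east is to give more target, do we leave it longer or charge more reagent?

| flask | starting material | reagent | free catalyst | temperature | remark | time |
|---|---|---|---|---|---|---|
| delta | 0.55 M | 1.2 equiv | 10 mol% | 80 °C | run made earlier |  |
| north-east | 0.50 M | 1.20 equiv | 10 mol% | 80 °C |  | 25 min |
| east | 0.50 M | 0.300 equiv | 10 mol% | 80 °C |  | 25 min |
| south | 0.50 M | 0.400 equiv | 10 mol% | 100 °C |  | 25 min |
| north | 0.50 M | 1.20 equiv | 20 mol% | 65 °C |  | 25 min |
| north-west | 1.5 M | 0.800 equiv | 10 mol% | 80 °C |  | 25 min |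
| west | 0.80 M | 2.40 equiv | 10 mol% | 110 °C |  | 25 min |

- delta (time / min: target / %): 2.00: 2; 4.00: 8; 6.00: 15; 8.00: 17

(scatter of a reading: 1.5 percentage points)

- the numbers in the tables scatter by 1.5 percentage points (one standard deviation)
- the earlier runs do not show what temperature does; that part of a forecast is a guess
- no earlier run changes the charge of free catalyst; that part of a forecast is a guess

* ranking by amount of target, in percent of the starting material charged, from high to low, at 25 min (north-east / east / south / north / north-west / west)
* the same order at 2.5 min (north-east / east / south / north / north-west / west)
* the amount of target, in percent of the starting material charged of the flask you put first, at 25 min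
* the amount of target, in percent of the starting material charged of the flask you put last, at 25 min

We start from the even case, one reagent used per target, which is our assumption. The reagent ceiling, the percent of the starting material charged that the charged reagent can turn into target, is then the equivalents read as percent; where reagent is under one equivalent, it is the limiting reagent. East's ceiling is

30.0%

and south's is 40.0%, so east has the lower one.

Now, how near does east get in the time? The delta run rose by

13 percentage points in 4.00 min,

and its last step of 2 points stands against a scatter of 1.5 points per reading, so we read no stop from it. Kept up to 25 min, that rise gives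

81.2%

We guess that this rise goes with [reagent], which is 0.660 M in delta and 0.150 M in east, so for east we reckon

18.5%

That lies under the ceiling, so east should still be climbing at 25 min, and we commit to it as last, at that figure. West has [reagent] of 1.92 M, and the same line runs past full conversion, so we put west first at 100 %, with its heat a guess. Our decision is to charge reagent: on our reckoning the room left under east's ceiling at 25 min is 11 points.

The forecast gave west > north-west > north > north-east > south > east at 25 min and west > north-west > south > north-east > north > east at 2.5 min, with 55% for the first flask and 20% for the last, and said “Temperature and catalyst effects are guesses”.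

The flask gives west > north-west > north-east > south > north > east at 25 min and west > south > north-west > north-east > east > north at 2.5 min, with west at 100% and east at 23.5%.

    catalyst intermediate C → catalyst intermediate D (k = 1.60 s⁻¹, Ea = 90.0 kJ mol⁻¹)
    catalyst intermediate D → free catalyst + target (k = 0.0399 s⁻¹, Ea = 84.0 kJ mol⁻¹)
    starting material + catalyst intermediate B → catalyst intermediate C (k = 0.0809 M⁻¹ s⁻¹, Ea = 74.0 kJ mol⁻¹)
    catalyst intermediate A ⇌ catalyst intermediate B (K = 54.0, k = 0.00958 s⁻¹, Ea = 95.0 kJ mol⁻¹, ΔH = −57.0 kJ mol⁻¹)
    reagent + free catalyst ⇌ catalyst intermediate A (K = 7.80 M⁻¹, k = 0.0550 M⁻¹ s⁻¹, Ea = 58.0 kJ mol⁻¹, ΔH = −59.0 kJ mol⁻¹)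
    (constants at 80 °C)

At 25 min east stands above the 18.5% we reckoned, has 17.5% of its reagent left unbound and has filled 78.3% of its ceiling. Left to 250 min, east reaches 30.0%, the ceiling of 30.0%. A neighbour of east charged with 1.20 equiv of reagent stands at 58.4% at 25 min. South, under its ceiling of 40.0%, holds 39.7% of target at 25 min, with its reagent down to 0.698% of its charge.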